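The target is cut at both bonds of the ketone carbonyl that joins lactone carbon C3 to ring C; this carbon is supplied as carbon monoxide. A palladium-catalysed carbonylative Suzuki–Miyaura coupling unites a 3-bromobutenolide, CO and 4-isopropoxyphenylboronic acid in one operation, forming C3–C(=O) and C(=O)–aryl. The feature exploited is the C3–Br bond of the lactone ring, the less reactive of the two bromines inherited from mucobromic acid, which is still in place after C4 has received ring B. The precursor is the (Z)-3-bromo-5-(4-methoxybenzylidene)butenolide carrying ring B as an isopropyl ether at C4, so ring A stays masked while rings B and C are later freed and brominated.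

Key step: step 4

Remark on the chemistry: ring A is the aryl of the C5 benzylidene, ring B the aryl on C4 and ring C the aryl of the C3 ketone. Compound 1 is used as the racemic lactol, and 8 arises as a mixture of diastereomers whose stereocentres disappear in the same flask, so neither needs stereocontrol. Tetronic acid, 4-isopropoxybenzoyl chloride, hexamethylditin (Me3SnSnMe3) and N-bromosuccinimide, used only in fallbacks, are taken as purchased.

Step 1
Reactants: 1 mucobromic acid (3,4-dibromo-5-hydroxyfuran-2(5H)-one)
Product: 3 3,4-dibromofuran-2(5H)-one, via open-chain hydroxy acid 2 (not isolated)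
Conditions: NaBH4, MeOH, 0 °C; then conc. H2SO4, 0 °C
Reagents that add atoms: none
Why: The lactol is in equilibrium with its open (Z)-formyl acid, whose aldehyde is reduced by borohydride, and on acidification the cis-disposed hydroxy acid 2 closes to the lactone (hydride reduction followed by acid-promoted lactonisation).

Step 2
Reactants: 3 3,4-dibromofuran-2(5H)-one; 4 4-isopropoxyphenylboronic acid
Product: 5 3-bromo-4-(4-isopropoxyphenyl)furan-2(5H)-one
Conditions: 4 (1.1 equiv), PdCl2(MeCN)2 (5 mol%), AsPh3 (20 mol%), Ag2O (3 equiv), THF, 65 °C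
Reagents that add atoms: none
Why: Zerovalent palladium inserts faster into C4–Br, the β-position of the enoate (a vinylogous acyl bromide), than into C3–Br, so a slight excess of 4 should give the C4-monoarylated lactone (site-selective Suzuki–Miyaura coupling).

Step 3
Reactants: 5 3-bromo-4-(4-isopropoxyphenyl)furan-2(5H)-one; 6 4-methoxybenzaldehyde
Product: 9 (Z)-3-bromo-4-(4-isopropoxyphenyl)-5-(4-methoxybenzylidene)furan-2(5H)-one, via silyloxyfuran 7 (not isolated), via silyl aldol adduct 8 (not isolated)
Conditions: TBSOTf (1.3 equiv), iPr2NEt (3 equiv), CH2Cl2, rt; then DBU (2 equiv), rt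
Reagents that add atoms: none
Why: TBSOTf and iPr2NEt convert 5 into silyloxyfuran 7, which attacks the silyl-activated aldehyde through C5 (vinylogous Mukaiyama aldol) to give 8, and DBU then removes the acidic C5–H and expels silanolate (E1cB) to give the thermodynamically preferred Z-alkene, in which ring A points away from ring B.

Step 4
Reactants: 9 (Z)-3-bromo-4-(4-isopropoxyphenyl)-5-(4-methoxybenzylidene)furan-2(5H)-one; 4 4-isopropoxyphenylboronic acid
Product: 10 (Z)-3-(4-isopropoxybenzoyl)-4-(4-isopropoxyphenyl)-5-(4-methoxybenzylidene)furan-2(5H)-one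
Conditions: CO (5 bar), PdCl2(dppf) (5 mol%), K2CO3 (3 equiv), 4 (1.5 equiv, added slowly), anisole, 80 °C
Reagents that add atoms: carbon monoxide, [C-]#[O+]
Why: PdCl2(dppf) is reduced in the flask to zerovalent palladium, which adds oxidatively to the C3–Br bond of 9 (the α-bromide of an enoate and the only carbon–halogen bond in the molecule); migratory insertion of CO then turns the vinylpalladium bromide into an acylpalladium species, the borate made from 4 and K2CO3 hands over its aryl group, and reductive elimination forms the C(=O)–aryl bond. The closest known reaction type is the carbonylative Suzuki–Miyaura coupling of vinyl and aryl bromides to aryl ketones. No ring is closed and no stereocentre is created; the Z-benzylidene is a spectator and is the more stable isomer. The selectivity required is carbonylation ahead of direct aryl transfer to the vinylpalladium bromide: C3 is flanked by the lactone carbonyl and ring B, which should hinder the bulky borate far more than the small CO, and the CO pressure together with the slow feed of 4 works in the same direction. Since the phenols of rings B and C are masked as isopropyl ethers and carry no bromine yet, the C3–Br bond has no aryl halide rival for oxidative addition, and no phenoxide is present to intercept the acylpalladium as an ester.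

Step 5
Reactants: 10 (Z)-3-(4-isopropoxybenzoyl)-4-(4-isopropoxyphenyl)-5-(4-methoxybenzylidene)furan-2(5H)-one
Product: 11 (Z)-3-(4-hydroxybenzoyl)-4-(4-hydroxyphenyl)-5-(4-methoxybenzylidene)furan-2(5H)-one
Conditions: BCl3 (1 M in CH2Cl2, 6 equiv), CH2Cl2, −78 → 0 °C; then H2O
Reagents that add atoms: none
Why: BCl3 ionises the two secondary O–isopropyl bonds at low temperature (SN1-like loss of the isopropyl group as 2-chloropropane), whereas the primary methyl ether of ring A, which has no ortho chelating carbonyl, should stay intact (selective Lewis-acid dealkylation of aryl isopropyl ethers).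

Step 6
Reactants: 11 (Z)-3-(4-hydroxybenzoyl)-4-(4-hydroxyphenyl)-5-(4-methoxybenzylidene)furan-2(5H)-one
Product: 12 (Z)-3-(3,5-dibromo-4-hydroxybenzoyl)-4-(3,5-dibromo-4-hydroxyphenyl)-5-(4-methoxybenzylidene)furan-2(5H)-one
Conditions: Br2 (4.1 equiv), NaOAc (5 equiv), 1,4-dioxane–H2O, 0 °C → rt
Reagents that add atoms: bromine, BrBr
Why: In the acetate-buffered aqueous medium the two free phenols react through their phenoxides at both positions ortho to OH (para is blocked) far faster than the methyl ether ring A or the electron-poor cross-conjugated alkene, the acetate takes up the HBr formed, and the bromine charge is limited to four equivalents (electrophilic aromatic bromination).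

Step 7
Reactants: 12 (Z)-3-(3,5-dibromo-4-hydroxybenzoyl)-4-(3,5-dibromo-4-hydroxyphenyl)-5-(4-methoxybenzylidene)furan-2(5H)-one
Product: 13 cadiolide A, (Z)-3-(3,5-dibromo-4-hydroxybenzoyl)-4-(3,5-dibromo-4-hydroxyphenyl)-5-(4-hydroxybenzylidene)furan-2(5H)-one
Conditions: BBr3 (1 M in CH2Cl2, 6 equiv), CH2Cl2, −78 °C → rt; then H2O
Reagents that add atoms: none
Why: BBr3 coordinates the one remaining ether oxygen and bromide attacks the methyl group (SN2), while the lactone, ketone, aryl bromides and Z-alkene are inert to the Lewis acid (BBr3 demethylation of an aryl methyl ether).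

Compound list
1 | mucobromic acid, 3,4-dibromo-5-hydroxyfuran-2(5H)-one (racemic lactol) | O=C1OC(O)C(Br)=C1Br | starting material
2 | (Z)-2,3-dibromo-4-hydroxybut-2-enoic acid | OC/C(Br)=C(/Br)C(=O)O | intermediate
3 | 3,4-dibromofuran-2(5H)-one | O=C1OCC(Br)=C1Br | intermediate
4 | 4-isopropoxyphenylboronic acid | CC(C)Oc1ccc(B(O)O)cc1 | starting material
5 | 3-bromo-4-(4-isopropoxyphenyl)furan-2(5H)-one | O=C1OCC(c2ccc(OC(C)C)cc2)=C1Br | intermediate
6 | 4-methoxybenzaldehyde | COc1ccc(C=O)cc1 | starting material
7 | tert-butyl{[3-bromo-4-(4-isopropoxyphenyl)furan-2-yl]oxy}dimethylsilane | CC(C)Oc1ccc(-c2coc(O[Si](C)(C)C(C)(C)C)c2Br)cc1 | intermediate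
8 | 3-bromo-5-[(tert-butyldimethylsilyloxy)(4-methoxyphenyl)methyl]-4-(4-isopropoxyphenyl)furan-2(5H)-one (mixture of diastereomers, configuration undefined) | O=C1OC(C(O[Si](C)(C)C(C)(C)C)c2ccc(OC)cc2)C(c2ccc(OC(C)C)cc2)=C1Br | intermediate
9 | (Z)-3-bromo-4-(4-isopropoxyphenyl)-5-(4-methoxybenzylidene)furan-2(5H)-one | O=C1O/C(=C\c2ccc(OC)cc2)C(c2ccc(OC(C)C)cc2)=C1Br | intermediate
10 | (Z)-3-(4-isopropoxybenzoyl)-4-(4-isopropoxyphenyl)-5-(4-methoxybenzylidene)furan-2(5H)-one | O=C1O/C(=C\c2ccc(OC)cc2)C(c2ccc(OC(C)C)cc2)=C1C(=O)c1ccc(OC(C)C)cc1 | intermediate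
11 | (Z)-3-(4-hydroxybenzoyl)-4-(4-hydroxyphenyl)-5-(4-methoxybenzylidene)furan-2(5H)-one | O=C1O/C(=C\c2ccc(OC)cc2)C(c2ccc(O)cc2)=C1C(=O)c1ccc(O)cc1 | intermediate
12 | (Z)-3-(3,5-dibromo-4-hydroxybenzoyl)-4-(3,5-dibromo-4-hydroxyphenyl)-5-(4-methoxybenzylidene)furan-2(5H)-one | O=C1O/C(=C\c2ccc(OC)cc2)C(c2cc(Br)c(O)c(Br)c2)=C1C(=O)c1cc(Br)c(O)c(Br)c1 | intermediate
13 | cadiolide A, (Z)-3-(3,5-dibromo-4-hydroxybenzoyl)-4-(3,5-dibromo-4-hydroxyphenyl)-5-(4-hydroxybenzylidene)furan-2(5H)-one | O=C1O/C(=C\c2ccc(O)cc2)C(c2cc(Br)c(O)c(Br)c2)=C1C(=O)c1cc(Br)c(O)c(Br)c1 | target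

Total step count: 7
Longest linear sequence: 7 steps (1 → 3 → 5 → 9 → 10 → 11 → 12 → 13)

Steps most likely to fail

Step 4. Aryl transfer may overtake CO insertion, so that ring C is attached directly to C3 without the carbonyl, or the carbonate may slowly open the crowded lactone at 80 °C. The fallback reverses the polarity of the union with known chemistry. It sets out from 9: palladium-catalysed stannylation with hexamethylditin (Me3SnSnMe3; Pd(PPh3)4, toluene, 100 °C) should give (Z)-4-(4-isopropoxyphenyl)-5-(4-methoxybenzylidene)-3-(trimethylstannyl)furan-2(5H)-one F1. A Stille acylation of F1 with 4-isopropoxybenzoyl chloride (CC(C)Oc1ccc(C(Cl)=O)cc1; PdCl2(PPh3)2, toluene, 80 °C) then forms the same C3–C(=O) bond, with the carbonyl carbon arriving already attached to ring C. The fallback comes back to the route at 10.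

Step 6. Chemoselectivity may be lost: bromine may also substitute ring A ortho to the methoxy group or add across the exocyclic alkene, or the ketone-deactivated ring C may be brominated incompletely. The fallback changes from free bromine in a protic medium, steered by the relative electron density of the rings, to bromine delivered by the free hydroxyl groups themselves in an aprotic medium. It sets out from 11 and uses N-bromosuccinimide (4 equiv) with catalytic iPr2NH in CH2Cl2 at 0 °C → rt. The amine relays bromine as a hydrogen-bonded N-bromo species that is regenerated in each turnover and transfers bromine only to the positions ortho to each phenol, so the methyl ether ring and the alkene have no means of directing it. The fallback comes back to the route at 12 and makes no new compound (F0).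

Step 2. The two C–Br bonds of 3 may not be discriminated well enough, giving double arylation, and 3 may degrade under the basic coupling conditions. The fallback attaches ring B where no second halide exists and introduces the C3 bromine afterwards. It sets out from boronic acid 4 and tetronic acid (O=C1C=C(O)CO1). Tosylation (TsCl, Et3N, CH2Cl2, 0 °C) should give 5-oxo-2,5-dihydrofuran-3-yl 4-methylbenzenesulfonate F2. Suzuki–Miyaura coupling of F2 with 4 (PdCl2(PPh3)2, aqueous Na2CO3, THF, 60 °C) should give 4-(4-isopropoxyphenyl)furan-2(5H)-one F3. Addition of Br2 across C3=C4 (CH2Cl2, 0 °C) should give 3,4-dibromo-4-(4-isopropoxyphenyl)dihydrofuran-2(3H)-one F4 as the racemic anti adduct, from which Et3N, added to the same flask, removes HBr (loss of the acidic C3–H and the benzylic C4 bromide). The fallback comes back to the route at 5.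

Further compounds
F1 | step 4 | (Z)-4-(4-isopropoxyphenyl)-5-(4-methoxybenzylidene)-3-(trimethylstannyl)furan-2(5H)-one | O=C1O/C(=C\c2ccc(OC)cc2)C(c2ccc(OC(C)C)cc2)=C1[Sn](C)(C)C
F0 | step 6 | none | none
F2 | step 2 | 5-oxo-2,5-dihydrofuran-3-yl 4-methylbenzenesulfonate | O=C1C=C(OS(=O)(=O)c2ccc(C)cc2)CO1
F3 | step 2 | 4-(4-isopropoxyphenyl)furan-2(5H)-one | O=C1C=C(c2ccc(OC(C)C)cc2)CO1
F4 | step 2 | 3,4-dibromo-4-(4-isopropoxyphenyl)dihydrofuran-2(3H)-one (racemic anti adduct, configuration not drawn because both stereocentres are lost in the same flask) | O=C1OCC(Br)(c2ccc(OC(C)C)cc2)C1Br
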